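The constants used here are those of an exercise; the flask was simulated.

A half-life of 19 min for starting material by step 3 alone stands far above the 0.680 min in which dissolution relaxes, so we read this flask as a slow drain behind a quick dissolver.

solid substrate 0.96 M; partner 1.10 equiv; time 80 min

* how much target there is at 80 min, in percent of the solid substrate charged
* the change that raises the amount of target at 80 min, in percent of the solid substrate charged most ("none" if none brings more than 2 percentage points) (Saturday's / Tuesday's / Wednesday's / none)
* amount of target at 80 min, in percent of the solid substrate charged, after Wednesday's

- Saturday's: doubling the dissolution coefficient of step 2, all else as stated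
- Tuesday's: doubling the amount of partner, all else as stated
- Wednesday's: doubling the solubility in step 2, all else as stated

    partner + intermediate A ⇌ intermediate B (K1 = 1.3 L mol⁻¹, k1 = 0.0040 L mol⁻¹ s⁻¹)
    solid substrate ⇌ starting material, rate k2*(cs2 - [starting material]) while solid is left; crystals form when [starting material] > cs2 (cs2 = 0.42 M, k2 = 0.017 s⁻¹)
    starting material → intermediate A (k3 = 6.2 × 10⁻⁴ s⁻¹)
    partner + intermediate A → target (k4 = 0.0017 L mol⁻¹ s⁻¹)
    intermediate B ⇌ intermediate C (K5 = 2.3, k5 = 0.0075 s⁻¹)

We climb the ladder from the fastest rung. Dissolution of the solid substrate comes first, so starting material soon holds the level S at which dissolution balances step 3: the solubility times the dissolution coefficient over the sum of that coefficient and k, the constant of step 3, which is 0.405 M. Next, intermediates B and C relax in 1.07 min, and intermediate A meets partner with forward half-lives of 2.7 min towards intermediate B and 6.4 min towards target, both shorter than step 3's, but these two hold for partner as charged, so we do not equate what step 3 delivers with target. On the rung of step 3, the feed kS is constant while solid lasts, for T = (c − S)/(kS) = 36.8 min, where c is the charge, and starting material then decays exponentially from S. Integrating step 3 gives D, the share of the charge delivered past step 3 by time t, as one minus (S/c)·exp(−k(t − T)).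

At 80 min we get D = 91.5 %, which leaves 8.50 % as starting material and caps target. After Wednesday's, the cap is 94.8 %. Partner does not enter D, so our reckoning stops at these ceilings.

The forecast gave 47 %, Tuesday's and 53.5 %, holding that “the starting material sits near its solubility”.

The simulation gives 50.2 % of target, Tuesday's as the best change with 7.5 percentage points against 5.3 points for Wednesday's and 0.49 points for Saturday's, and 55.5 % after Wednesday's; net turnover through step 3 is 91.2 %, beside our D of 91.5 %.

Partner has no place in D, so the neighbouring flask with 0.440 equiv of partner is reckoned at the same 91.5 % delivered and 8.50 % starting material, and that flask reads 8.77 % of starting material. Its delivered material lies differently: partner, the limiting reagent there, has 9.90 % of its own charge left, intermediate A stands at 51.6 %, intermediates B and C together at 12.2 %, and target at 27.4 %.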